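All runs were generated by integration with made-up constants; noise was put on by code.

No run here changes the charge of Zd, so the readings cannot show directly what a smaller charge does; what they do show is a lag (induction period), and we reckon with that.

| setting | south-west | south-east | west | flask |
|---|---|---|---|---|
| Za | 0.25 M | 0.25 M | 0.38 M | 0.25 M |
| Zb | 0.12 M | 0.19 M | 0.25 M | 0.250 M |
| Zd | 20 mM | 20 mM | 20 mM | 20 mM |
| remark | run made earlier | run made earlier | run made earlier |  |

- south-west (time / min: Zf / %, Za / %): 3.00: 1.3, 99.0; 6.00: 4.0, 95.6; 10.0: 11.7, 88.9; 15.0: 21.5, 81.5; 20.0: 27.4, 72.1; 25.0: 32.7, 67.2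
- south-east (time / min: Zf / %, Za / %): 2.00: 0, 99.4; 3.00: 2.5, 98.2; 4.00: 4.4, 96.5; 6.00: 6.8, 93.1; 10.0: 18.7, 83.7; 15.0: 31.2, 70.7; 25.0: 50.3, 48.1
- west (time / min: Zf / %, Za / %): 5.00: 5.1, 96.1; 10.0: 14.7, 85.1; 15.0: 25.7, 72.4; 20.0: 38.0, 61.2; 25.0: 45.7, 56.5

(scatter of a reading: 1 percentage point)

- no earlier run changes the charge of Zd; that part of a forecast is a guess

1. factor on the rate of making Zf when 30% of the Za are converted if Zb is charged twice over
2. factor on the rate when 30% of the Za are converted if Zd is charged at 4.0 mM instead

In the west run, which has the flask's Zb charge, Zf climbs from 5.1% at 5.00 min to 25.7% at 15.0 min. So between these two readings of the west run Zf grows as time to the power n = 1.47, the lag exponent, a reading that carries the scatter of 1 percentage point on its small first value. Our rule follows from it. If a setting multiplies the height of the Zf curve at each time by f, and we hold n at the west run's reading, a given conversion comes sooner by f^(1/n), and the rate there, which is n times the conversion over the time, changes by that same f^(1/n) and not by f.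

First we turn Zb. Taking one Zb per Za, Zb left at 30% conversion goes from 0.175 M to 0.425 M; if we take the ratio of these two as f, our rule gives 1.83.

Then we turn Zd. If the height of the curve follows the charge of Zd, which is our guess, f is 0.200, and the rule gives 0.335.

The forecast gives 1.55 (1.2 to 2.1) for the doubled Zb and, differing from our figure, 0.2 (0.08 to 0.45) for the smaller Zd charge, the latter with the caution that “activation or dimer behaviour could shift this, so it is a wide guess”.

The simulation gives 1.78 for Zb, within the forecast's tolerance and beside our 1.83, and 0.342 for Zd, which is 1.71 times the forecast's value.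

    Za + Zb + Zc → Zf + Zc, rate k1*[Za]*[Zb]*[Zc]/(1 + ([Za]/sat1)) (3.20 mM, k = 100 M⁻² s⁻¹)
    Zd → Zc (k = 2.60 × 10⁻⁴ s⁻¹)
    Zb ⇌ Ze (K = 1.20, k = 2.40 × 10⁻⁴ s⁻¹)

In the flask, the half-life of Zd turning into Zc, 44 min at 40.0 min, is longer than the 12.1 min taken to reach 30% conversion, and at 20.0 min Zc is still 26.8% of the catalyst. On the flask charged with 4.0 mM Zd, the lag exponent 1.47 gave 0.335 against the simulated 0.342. That flask reaches the same conversion with 38.0% of its catalyst as Zc.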